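Readings and results are calculated with constants of no real substance, and the scatter is random.

You cannot raise the excess of J over D without spending J: in the epsilon run J stood at 20.7% and D at 3.3% after 90.0 s, each from half of the charge.

all flasks: Q 0.1 mol%

| charge | D | J | G | remark | time |
|---|---|---|---|---|---|
| epsilon | 0.20 M | 0.20 M | 3 equiv | run made earlier |  |
| eta | 0.45 M | 0.45 M | 3 equiv | run made earlier |  |
| flask | 0.30 M | 0.30 M | 3.00 equiv |  | 2.5 min |

- epsilon (time / s: J / %, D / %, E / %): 10.0: 43.2, 31.2, 15.1; 12.0: 41.7, 28.9, 16.6; 20.0: 38.1, 21.9, 21.1; 30.0: 34.8, 15.9, 25.6; 50.0: 29.2, 9.1, 31.2; 90.0: 20.7, 3.3, 36.5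
- eta (time / s: J / %, D / %, E / %): 10.0: 27.1, 6.8, 34.1; 20.0: 18.5, 1.9, 38.7; 30.0: 13.7, 0.5, 42.1; 50.0: 7.1, 0, 45.2; 60.0: 5.6, 0.4, 46.6; 90.0: 2.7, 0, 47.9

(standard deviation of a reading: 0.3 percentage points)

* whether the excess of J over D among what is left of the two reaches 90% by 2.5 min (no / yes)
* the highest excess of J over D among what is left of the two up to 2.5 min

So carry the selectivity factor, read there as s = 3.08, the logarithm of the fraction of D left over the logarithm of the fraction of J left. The eta run reads 3.26 at 10.0 s, so I freeze s. Then cD/cJ equals the fraction of J left raised to the power s minus one, and an excess of 90% asks for J at 12.2% of the charge, with time out of the sum.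

Two versions of the flask bracket the clock. The slow version is the epsilon run: extrapolated at the pace read late in that run, 0.00860 s⁻¹, its J gets there, by this estimate, near 2.53 min, just past the limit of 2.5 min. The fast version is the eta run, whose J had passed that mark by 50.0 s, reading 7.1%. The flask, at 0.30 M, lies between those charges, and at 30.0 s J read 13.7% in eta against 34.8% in epsilon. I therefore say yes, with a top excess above 90%.

The forecast, holding that “selectivity is constant and each enantiomer decays first order”, says yes, with a top of 99%, between 97% and 99.8%.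

The flask gives yes and a top excess of 98.7%.

    G + Q + D → Q + E (k = 630 M⁻² s⁻¹)
    G + Q + J → Q + L (k = 200 M⁻² s⁻¹)
    E ⇌ L (k = 0.110 s⁻¹)
    Q ⇌ X (K = 0.670, k = 0.150 s⁻¹)

In the flask the excess passed 90% at 1.24 min, with J at 12.7% of the charge against the 12.2% reckoned from s. On the eta run, s turns the J reading of 18.5% at 20.0 s into D of 2.34%, where D was read as 1.9%.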